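**Plan**

1. The target is a 7-methoxycoumarin (ring A benzo, ring B the pyranone O1–C2–C3–C4–C4a–C8a) bearing at C3 an enedione ring C: C1' on C3, C2'H, C3'=O, C4'(OH)(prenyl), C5'H2, C6'=O.
2. Retrosynthesis: the C3'/C6' carbonyls and the C4'–CH2 bond are traced back to a 4-hydroxy-2,5-dimethoxyphenyl group (phenol oxygen on C4', methoxy groups on C3' and C6'). Ring B is then cut at C4–C4a and at O1–C2, and the acrylate at C3–C4.
3. Enabling feature: in ring B, C4a lies para to the C7 methoxy group and ortho to O1, so a C4 oxocarbenium carbon held by the C2 ester on a 3-methoxyphenyl ring can bond to it intramolecularly.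
4. Forward: arylacetate, then methoxyacrylate, then 3-methoxyphenyl ester, then ring B closed at C4–C4a (ring A is bought). Ring C is then dearomatised to its C3' monoketal, allyl is added at C4' and converted to prenyl by metathesis (a prenylboron reagent would transpose to the 1,1-dimethylallyl isomer), and the masks are hydrolysed.
5. Stereochemistry: the only stereocenter, C4' (R), comes from a catalyst-controlled allylboration of the C4' ketone, whose faces are distinguished by the ketal carbon C3' against the vinylic C5'.
6. The C4' oxygen travels as an isopropyl ether, which should be inert to triflic acid and leaves with BCl3 ahead of the methyl ethers.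

Key step: step 7

Assumption: 3,3'-dibromo-BINOL distinguishes the two faces in step 10 on the model of aryl methyl ketones (ketal carbon C3' as the large flank, vinylic C5' as the small one); the enantiomer of the diol that delivers the (R)-carbinol is fixed from the configuration of the first adduct, and the route is written for it.

**Route**

Step 1
Reactants: 1 4-hydroxy-2,5-dimethoxybenzaldehyde
Product: 2 4-isopropoxy-2,5-dimethoxybenzaldehyde
Conditions: 2-bromopropane, K2CO3, DMF, 60 °C
Reagents that add atoms: 2-bromopropane, CC(C)Br
Why: Williamson etherification of the phenoxide; the secondary ether has neither a sigmatropic nor a stabilised-cation exit in strong acid, so it should survive the triflic acid step and still be cleaved selectively by BCl3.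

Step 2
Reactants: 2 4-isopropoxy-2,5-dimethoxybenzaldehyde
Product: 3 1-isopropoxy-2,5-dimethoxy-4-[2-(methylsulfanyl)-2-(methylsulfinyl)ethenyl]benzene
Conditions: CH3S(O)CH2SCH3, benzyltrimethylammonium hydroxide (Triton B, cat.), THF, reflux
Reagents that add atoms: methyl (methylsulfinyl)methyl sulfide, CSCS(C)=O
Why: Knoevenagel-type condensation of the aldehyde with the doubly sulfur-stabilised carbanion (Ogura–Tsuchihashi homologation), which brings in the future lactone carbon C2 at the carboxyl oxidation level.

Step 3
Reactants: 3 1-isopropoxy-2,5-dimethoxy-4-[2-(methylsulfanyl)-2-(methylsulfinyl)ethenyl]benzene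
Product: 4 methyl 2-(4-isopropoxy-2,5-dimethoxyphenyl)acetate
Conditions: HCl, MeOH, 0 °C to rt
Reagents that add atoms: methanol, CO
Why: Acid-mediated methanolysis of the ketene dithioacetal S-oxide (Pummerer-type collapse) should unveil the methyl arylacetate directly, and the aryl ethers are inert to methanolic HCl.

Step 4
Reactants: 4 methyl 2-(4-isopropoxy-2,5-dimethoxyphenyl)acetate
Product: 6 methyl (E)-2-(4-isopropoxy-2,5-dimethoxyphenyl)-3-methoxyprop-2-enoate, via sodium formyl-ester enolate 5 (not isolated)
Conditions: NaH, HCO2Me, DMF, 0 °C to rt; then Me2SO4, rt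
Reagents that add atoms: methyl formate, COC=O; dimethyl sulfate, COS(=O)(=O)OC
Why: Crossed Claisen formylation of the ester enolate, then O-methylation of the formyl enolate by the hard electrophile Me2SO4, is the standard entry to (E)-β-methoxyacrylates; the alkene geometry is immaterial because the key step ionises this bond.

Step 5
Reactants: 6 methyl (E)-2-(4-isopropoxy-2,5-dimethoxyphenyl)-3-methoxyprop-2-enoate
Product: 7 (E)-2-(4-isopropoxy-2,5-dimethoxyphenyl)-3-methoxyprop-2-enoic acid
Conditions: LiOH·H2O, THF/MeOH/H2O, 50 °C; then 1 M HCl to pH 3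
Reagents that add atoms: lithium hydroxide, [Li+].[OH-]
Why: Saponification by acyl-oxygen cleavage of the methyl ester; the vinylogous carbonate is a poor Michael acceptor, so the enol ether should survive.

Step 6
Reactants: 7 (E)-2-(4-isopropoxy-2,5-dimethoxyphenyl)-3-methoxyprop-2-enoic acid; 8 3-methoxyphenol
Product: 9 3-methoxyphenyl (E)-2-(4-isopropoxy-2,5-dimethoxyphenyl)-3-methoxyprop-2-enoate
Conditions: DCC, DMAP (cat.), CH2Cl2, 0 °C to rt
Reagents that add atoms: none
Why: Steglich esterification through the O-acylisourea and the acylpyridinium ion forms the O1–C2 bond that tethers the nucleophilic arene to the masked C4 aldehyde.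

Step 7
Reactants: 9 3-methoxyphenyl (E)-2-(4-isopropoxy-2,5-dimethoxyphenyl)-3-methoxyprop-2-enoate
Product: 11 3-(4-isopropoxy-2,5-dimethoxyphenyl)-7-methoxycoumarin, via 4-methoxy-3,4-dihydrocoumarin 10 (not isolated)
Conditions: TfOH (2 equiv), CH2Cl2, 0 °C to rt
Reagents that add atoms: none
Why: TfOH protonates the enol ether of 9 at C3 to give a methoxycarbenium ion at C4, which the 3-methoxyphenyl ring attacks through the carbon para to its methoxy group and ortho to the ester oxygen, forming C4–C4a and dihydrocoumarin 10; acid-promoted loss of methanol from the now benzylic, para-methoxy-activated C4 then aromatises the pyranone to 11. The closest known reaction type is the Pechmann-type acid cyclisation of aryl esters (and anilides) of 3-alkoxyacrylic or formylacetic acids to coumarins (and quinolin-2-ones). Ring B closes in a 6-exo-trig mode at the oxocarbenium carbon, as an intramolecular Friedel–Crafts alkylation. No stereocenter remains after the step, so the acrylate geometry and the two centres of 10 are of no consequence. The selectivity needed is regiochemical: of the two carbons ortho to the ester oxygen, the one para to the methoxy group is activated and unhindered, whereas the one between the two oxygens is only ortho-activated and crowded, so the 7-methoxy isomer should result. The C3 aryl group could reach C4 only through a three-membered ring, and its isopropyl ether offers the acid no low-energy cleavage path, so both should pass through unchanged.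

Step 8
Reactants: 11 3-(4-isopropoxy-2,5-dimethoxyphenyl)-7-methoxycoumarin
Product: 12 3-(4-hydroxy-2,5-dimethoxyphenyl)-7-methoxycoumarin
Conditions: BCl3 (1 M in CH2Cl2), CH2Cl2, −78 to 0 °C; H2O work-up
Reagents that add atoms: none
Why: Lewis-acid ether cleavage in which the boron-complexed secondary isopropyl group departs as 2-chloropropane far faster than any methyl group, so only the C4' phenol should be freed.

Step 9
Reactants: 12 3-(4-hydroxy-2,5-dimethoxyphenyl)-7-methoxycoumarin
Product: 13 7-methoxy-3-(3,3,6-trimethoxy-4-oxocyclohexa-1,5-dien-1-yl)coumarin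
Conditions: PhI(OAc)2, MeOH/CH2Cl2, 0 °C; used without delay
Reagents that add atoms: methanol, CO
Why: Oxidative dearomatisation of a 2-methoxyphenol by a trivalent iodine reagent: the phenoxenium ion is captured by methanol at the methoxy-bearing C3' (the best cation-stabilising site, the para carbon C1' being blocked by the coumarinyl group) to give the o-quinone monoketal, whose C1' and C6' substituents should slow Diels–Alder dimerisation.

Step 10
Reactants: 13 7-methoxy-3-(3,3,6-trimethoxy-4-oxocyclohexa-1,5-dien-1-yl)coumarin
Product: 14 3-[(4R)-4-allyl-4-hydroxy-3,3,6-trimethoxycyclohexa-1,5-dien-1-yl]-7-methoxycoumarin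
Conditions: allylB(OiPr)2, 3,3'-Br2-BINOL (15 mol%) as the enantiomer that leads to the (R)-carbinol, PhMe/PhCF3, −35 °C; pH 7 buffer work-up, Et3N-deactivated silica
Reagents that add atoms: allyldiisopropoxyborane, C=CCB(OC(C)C)OC(C)C
Why: Proposed new method: chiral-diol-catalysed allylboration is established for aryl and α,β-unsaturated ketones but not for o-quinone monoketals; exchange of one isopropoxy group for the binaphthol should give a more Lewis acidic chiral allylboronate that delivers allyl to the C4' carbonyl through a closed six-membered chair transition state (hence strictly 1,2), with the quaternary ketal carbon C3' and the vinylic C5'H as large and small flanks so that one face is selected and, with the appropriate hand of the diol, the (R)-carbinol results; the closest known reaction type is the Schaus-type asymmetric allylboration of enones.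

Step 11
Reactants: 14 3-[(4R)-4-allyl-4-hydroxy-3,3,6-trimethoxycyclohexa-1,5-dien-1-yl]-7-methoxycoumarin
Product: 15 3-[(4R)-4-hydroxy-3,3,6-trimethoxy-4-(3-methylbut-2-en-1-yl)cyclohexa-1,5-dien-1-yl]-7-methoxycoumarin
Conditions: second-generation Grubbs catalyst (H2IMes)(PCy3)Cl2Ru=CHPh (5 mol%), 2-methyl-2-butene/CH2Cl2, 35 °C
Reagents that add atoms: 2-methyl-2-butene, CC=C(C)C
Why: Olefin cross-metathesis exchanges the methylene terminus of the monosubstituted allyl alkene for isopropylidene, while the trisubstituted, heteroatom-substituted ring alkenes and the coumarin C3=C4 bond are too hindered or electron-poor to react and C4' is untouched.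

Step 12
Reactants: 15 3-[(4R)-4-hydroxy-3,3,6-trimethoxy-4-(3-methylbut-2-en-1-yl)cyclohexa-1,5-dien-1-yl]-7-methoxycoumarin
Product: 17 3-[(4R)-4-hydroxy-4-(3-methylbut-2-en-1-yl)-3,6-dioxocyclohex-1-en-1-yl]-7-methoxycoumarin (CNP0250763.1), via ketal enone 16 (not isolated)
Conditions: AcOH/THF/H2O, 0 °C to rt; then 1 M HCl (cat.), THF/H2O, 0 °C to rt
Reagents that add atoms: water, O
Why: Two-stage acetal hydrolysis: general-acid protonation of the C5'=C6' enol ether at C5' gives the C6' ketone, then specific-acid hydrolysis of the C3' dimethyl ketal gives the enedione; no bond to C4' is broken, so (R) is retained, and the two oxygens on C3' inductively disfavour ionisation of the allylic C4'–OH in the first stage.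

**Compound list**

1 | 4-hydroxy-2,5-dimethoxybenzaldehyde | COc1cc(C=O)c(OC)cc1O | starting material
2 | 4-isopropoxy-2,5-dimethoxybenzaldehyde | COc1cc(C=O)c(OC)cc1OC(C)C | intermediate
3 | 1-isopropoxy-2,5-dimethoxy-4-[2-(methylsulfanyl)-2-(methylsulfinyl)ethenyl]benzene (alkene geometry and sulfur configuration uncontrolled and without consequence) | COc1cc(C=C(SC)S(C)=O)c(OC)cc1OC(C)C | intermediate
4 | methyl 2-(4-isopropoxy-2,5-dimethoxyphenyl)acetate | COC(=O)Cc1cc(OC)c(OC(C)C)cc1OC | intermediate
5 | sodium enolate of methyl 2-(4-isopropoxy-2,5-dimethoxyphenyl)-3-oxopropanoate | [Na+].[O-]C=C(C(=O)OC)c1cc(OC)c(OC(C)C)cc1OC | intermediate (not isolated)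
6 | methyl (E)-2-(4-isopropoxy-2,5-dimethoxyphenyl)-3-methoxyprop-2-enoate | CO/C=C(/C(=O)OC)c1cc(OC)c(OC(C)C)cc1OC | intermediate
7 | (E)-2-(4-isopropoxy-2,5-dimethoxyphenyl)-3-methoxyprop-2-enoic acid | CO/C=C(/C(O)=O)c1cc(OC)c(OC(C)C)cc1OC | intermediate
8 | 3-methoxyphenol | COc1cccc(O)c1 | starting material
9 | 3-methoxyphenyl (E)-2-(4-isopropoxy-2,5-dimethoxyphenyl)-3-methoxyprop-2-enoate | CO/C=C(/C(=O)Oc1cccc(OC)c1)c1cc(OC)c(OC(C)C)cc1OC | intermediate (key-step precursor)
10 | 3-(4-isopropoxy-2,5-dimethoxyphenyl)-4,7-dimethoxy-3,4-dihydrocoumarin (racemic, both diastereomers) | COC1C(c2cc(OC)c(OC(C)C)cc2OC)C(=O)Oc2cc(OC)ccc12 | intermediate (not isolated)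
11 | 3-(4-isopropoxy-2,5-dimethoxyphenyl)-7-methoxycoumarin | COc1ccc2cc(-c3cc(OC)c(OC(C)C)cc3OC)c(=O)oc2c1 | intermediate (key-step product)
12 | 3-(4-hydroxy-2,5-dimethoxyphenyl)-7-methoxycoumarin | COc1ccc2cc(-c3cc(OC)c(O)cc3OC)c(=O)oc2c1 | intermediate
13 | 7-methoxy-3-(3,3,6-trimethoxy-4-oxocyclohexa-1,5-dien-1-yl)coumarin | COc1ccc2cc(C3=CC(OC)(OC)C(=O)C=C3OC)c(=O)oc2c1 | intermediate
14 | 3-[(4R)-4-allyl-4-hydroxy-3,3,6-trimethoxycyclohexa-1,5-dien-1-yl]-7-methoxycoumarin | COc1ccc2cc(C3=CC(OC)(OC)[C@@](O)(CC=C)C=C3OC)c(=O)oc2c1 | intermediate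
15 | 3-[(4R)-4-hydroxy-3,3,6-trimethoxy-4-(3-methylbut-2-en-1-yl)cyclohexa-1,5-dien-1-yl]-7-methoxycoumarin | COc1ccc2cc(C3=CC(OC)(OC)[C@@](O)(CC=C(C)C)C=C3OC)c(=O)oc2c1 | intermediate
16 | 3-[(4R)-4-hydroxy-3,3-dimethoxy-4-(3-methylbut-2-en-1-yl)-6-oxocyclohex-1-en-1-yl]-7-methoxycoumarin | COc1ccc2cc(C3=CC(OC)(OC)[C@@](O)(CC=C(C)C)CC3=O)c(=O)oc2c1 | intermediate (not isolated)
17 | 3-[(4R)-4-hydroxy-4-(3-methylbut-2-en-1-yl)-3,6-dioxocyclohex-1-en-1-yl]-7-methoxycoumarin (CNP0250763.1) | COc1ccc2cc(C3=CC(=O)[C@@](O)(CC=C(C)C)CC3=O)c(=O)oc2c1 | target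

**Step count and risks**

Total steps: 12. Longest linear sequence: 12 steps (1 to 17); 3-methoxyphenol 8 enters at step 6.

Steps most likely to fail:

Step 10 (proposed method). The allylboration may stall on a carbonyl that is both a vinylogous ester and flanked by a quaternary ketal, or the catalyst may discriminate the two faces poorly. The fallback obtains the stereocenter by resolution with known chemistry. Setting out from 13, a Barbier allylation with allyl bromide and In powder in DMF at rt (1,2-selective for ketones and tolerant of lactones) should give the racemic carbinol rac-3-[4-allyl-4-hydroxy-3,3,6-trimethoxycyclohexa-1,5-dien-1-yl]-7-methoxycoumarin F1. Preparative HPLC on an amylose tris(3,5-dimethylphenylcarbamate) stationary phase then separates 14 from its (S)-enantiomer F2, and the route is rejoined at 14.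

Step 12. During the first stage the allylic C4' hydroxyl may ionise with help from the neighbouring enol ether (Stork–Danheiser-type transposition), or the ketol may dehydrate later, in either case erasing the stereocenter; reversible ionisation would erode the enantiomeric purity. The fallback activates the enol ether with an electrophilic halogen instead of a proton. Setting out from 15, one equivalent of N-iodosuccinimide in THF/H2O with NaHCO3 at −20 °C should attack the enol ether, far more nucleophilic than the prenyl alkene, and give after loss of methanol the α-iodoketone 3-[4-hydroxy-5-iodo-3,3-dimethoxy-4-(3-methylbut-2-en-1-yl)-6-oxocyclohex-1-en-1-yl]-7-methoxycoumarin F3. Radical deiodination with Bu3SnH and Et3B/air in toluene at rt (a radical rather than an enolate, so no β-elimination of the hydroxyl) returns the route at 16, which is isolated and subjected only to the second, ketal-hydrolysing stage of step 12.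

Step 7. Acyl transfer to the ring (Fries pathway, leading on to the chromone series), closure at the carbon between the two oxygens, or acid loss of the isopropyl group may compete with the desired closure. The fallback builds ring B by a different bond, C3–C4. Setting out from 4, saponification (LiOH, THF/H2O) gives 2-(4-isopropoxy-2,5-dimethoxyphenyl)acetic acid F4, and Perkin–Oglialoro condensation with commercial 2-hydroxy-4-methoxybenzaldehyde (COc1ccc(C=O)c(O)c1) in Ac2O/Et3N at 110 °C should give the 3-arylcoumarin directly, rejoining the route at 11.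

**Further compounds**

F1 | step 10 | rac-3-[4-allyl-4-hydroxy-3,3,6-trimethoxycyclohexa-1,5-dien-1-yl]-7-methoxycoumarin | COc1ccc2cc(C3=CC(OC)(OC)C(O)(CC=C)C=C3OC)c(=O)oc2c1
F2 | step 10 | 3-[(4S)-4-allyl-4-hydroxy-3,3,6-trimethoxycyclohexa-1,5-dien-1-yl]-7-methoxycoumarin | COc1ccc2cc(C3=CC(OC)(OC)[C@](O)(CC=C)C=C3OC)c(=O)oc2c1
F3 | step 12 | 3-[(4S)-4-hydroxy-5-iodo-3,3-dimethoxy-4-(3-methylbut-2-en-1-yl)-6-oxocyclohex-1-en-1-yl]-7-methoxycoumarin (carbinol carbon arranged as in 16, descriptor changed by priority only; both epimers at the iodinated carbon) | COc1ccc2cc(C3=CC(OC)(OC)[C@@](O)(CC=C(C)C)C(I)C3=O)c(=O)oc2c1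
F4 | step 7 | 2-(4-isopropoxy-2,5-dimethoxyphenyl)acetic acid | OC(=O)Cc1cc(OC)c(OC(C)C)cc1OC
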